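## Retrosynthetic overview

Isochromene numbering: C1H2–O2–C3(=C4H)–C4a(=C5Cl)–C6(=O)–C7(Me)(OH)–C8H(OH)–C8aH, with C8a bonded to C1 and C4a.

1. The target comes from its 7,8-O-isobutylidene acetal, a dioxolane that is not in the target, by hydrolysis.
2. The pyran ring (C1, O2, C3, C4, C4a, C8a) is opened at O2–C3 and at C4–C4a. This leads to a hydroxy ynenone, and further back to the side-chain alkyne plus a vinylogous ester with its carbonyl at C4a and its methoxy group on C6. The enabling feature is the doubly vinylogous ester O2–C3=C4–C4a=C5–C6=O that runs through the pyran ring and the carbocycle: C3 is the δ-carbon of a C6 ketone, and C6/C4a are related by a 1,3-carbonyl transposition.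
3. The carbocycle is never closed: it is the benzene ring of 3-methoxy-4-methylphenol, dearomatised at C7 to a para-quinol. A tethered oxa-Michael addition (temporary dioxolane O7–CH(i-Pr)–O8) then sets C8 and C8a from C7 and sorts the enantiomers.
4. The side-chain dienynol comes from ethyl (S)-3-hydroxybutanoate by Fráter–Seebach methylation, Wittig and Horner–Wadsworth–Emmons olefinations.
5. Ring order: carbocycle (from the arene), temporary dioxolane, pyran ring (last ring of the skeleton), then removal of the dioxolane.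

Key step: step 13

Assumption: one enantiomer of the phosphoric acid selectively consumes (4R)-5 in step 5 (which one is to be established on the first run); the acetal carbon is drawn in the expected exo configuration, which is immaterial because step 14 removes it.

## Route

Step 1
Reactants: 1 3-methoxy-4-methylphenol
Product: 2 2-hydroxy-4-methoxy-5-methylbenzaldehyde
Conditions: (CH2O)n, MgCl2, Et3N, MeCN, reflux
Reagents that add atoms: paraformaldehyde (as formaldehyde), C=O
Why: Magnesium-phenoxide-directed ortho-formylation (Casnati–Skattebøl reaction) should occur only ortho to the hydroxyl and at the less hindered ortho carbon (para to OMe, not the one flanked by OH and OMe), which puts the future C1 on the future C8a.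

Step 2
Reactants: 2 2-hydroxy-4-methoxy-5-methylbenzaldehyde
Product: 3 2-(hydroxymethyl)-5-methoxy-4-methylphenol
Conditions: NaBH4, MeOH, 0 °C
Reagents that add atoms: none
Why: Borohydride reduction of an aryl aldehyde to the benzylic alcohol is routine and leaves the phenol and the aryl ether untouched.

Step 3
Reactants: 3 2-(hydroxymethyl)-5-methoxy-4-methylphenol
Product: 4 2-{[(tert-butyldimethylsilyl)oxy]methyl}-5-methoxy-4-methylphenol
Conditions: TBSCl (1.05 equiv), imidazole, CH2Cl2, 0 °C
Reagents that add atoms: tert-butyldimethylsilyl chloride, CC(C)(C)[Si](C)(C)Cl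
Why: With one equivalent of silyl chloride in the cold, the primary benzylic hydroxyl should be silylated in preference to the hydrogen-bonded phenol (selective silyl ether formation), which masks the future C1 hydroxyl against the oxidant of step 4.

Step 4
Reactants: 4 2-{[(tert-butyldimethylsilyl)oxy]methyl}-5-methoxy-4-methylphenol
Product: 5 rac-4-hydroxy-5-methoxy-4-methyl-2-{[(tert-butyldimethylsilyl)oxy]methyl}cyclohexa-2,5-dien-1-one
Conditions: PhI(OAc)2, MeCN/H2O, 0 °C
Reagents that add atoms: water, O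
Why: Trivalent-iodine oxidation of a para-alkylphenol gives a phenoxenium-type species that water captures at the methyl-bearing para carbon (hydrative oxidative dearomatisation to a para-quinol); this creates C7 with its methyl and hydroxyl groups as a racemate, with the methoxy group on a vinylogous-ester arm and the silyloxymethyl group on a plain enone arm.

Step 5
Reactants: 5 rac-4-hydroxy-5-methoxy-4-methyl-2-{[(tert-butyldimethylsilyl)oxy]methyl}cyclohexa-2,5-dien-1-one
Product: 6 (2S,3aR,4S,7aR)-4-{[(tert-butyldimethylsilyl)oxy]methyl}-7-methoxy-7a-methyl-2-(propan-2-yl)-3a,4-dihydro-1,3-benzodioxol-5(7aH)-one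
Conditions: i-PrCHO, 3,3'-bis(2,4,6-triisopropylphenyl)-1,1'-binaphthalene-2,2'-diyl hydrogen phosphate (cat., the enantiomer that consumes (4R)-5), 4 Å MS, PhMe, rt, stopped near half conversion
Reagents that add atoms: 2-methylpropanal, CC(C)C=O
Why: In this chiral-phosphoric-acid-catalysed acetalisation/oxa-Michael cascade the C7 hydroxyl forms a hemiacetal whose oxygen adds to C8 of the only competent enone arm (the other arm is capped by OMe), so the tether delivers O8 cis to O7; the enol should then be protonated at C8a on the convex face anti to the new dioxolane (C1 cis to O8), and the catalyst's arm selectivity on para-quinols becomes enantiomer selectivity here, so that (4R)-5 should be consumed and (4S)-5 left behind (kinetic resolution).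

Step 6
Reactants: 6 (2S,3aR,4S,7aR)-4-{[(tert-butyldimethylsilyl)oxy]methyl}-7-methoxy-7a-methyl-2-(propan-2-yl)-3a,4-dihydro-1,3-benzodioxol-5(7aH)-one
Product: 7 (2S,3aR,4S,7aR)-6-chloro-4-{[(tert-butyldimethylsilyl)oxy]methyl}-7-methoxy-7a-methyl-2-(propan-2-yl)-3a,4-dihydro-1,3-benzodioxol-5(7aH)-one
Conditions: N-chlorosuccinimide, CH2Cl2, 0 °C → rt
Reagents that add atoms: N-chlorosuccinimide, O=C1CCC(=O)N1Cl
Why: The α-carbon of the vinylogous ester (C5) is its only nucleophilic carbon, so electrophilic α-chlorination of the 3-alkoxy-enone should place the chlorine there.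

Step 7
Reactants: 8 ethyl (3S)-3-hydroxybutanoate
Product: 9 ethyl (2S,3S)-3-hydroxy-2-methylbutanoate
Conditions: LiN(i-Pr)2 (2.2 equiv), THF, −50 → −20 °C; MeI, DMPU, −78 → 0 °C
Reagents that add atoms: iodomethane, CI
Why: In the Fráter–Seebach alkylation the chelated alkoxide–enolate dianion is methylated anti to the C3 substituent, which sets the (2S) centre in the anti relationship needed for C5' and C6' of the side chain.

Step 8
Reactants: 9 ethyl (2S,3S)-3-hydroxy-2-methylbutanoate
Product: 10 ethyl (2S,3S)-3-[(tert-butyldimethylsilyl)oxy]-2-methylbutanoate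
Conditions: TBSCl, imidazole, DMF, rt
Reagents that add atoms: tert-butyldimethylsilyl chloride, CC(C)(C)[Si](C)(C)Cl
Why: Standard silyl ether formation protects the secondary hydroxyl for the hydride reduction and the two olefinations.

Step 9
Reactants: 10 ethyl (2S,3S)-3-[(tert-butyldimethylsilyl)oxy]-2-methylbutanoate
Product: 11 (2S,3S)-3-[(tert-butyldimethylsilyl)oxy]-2-methylbutanal
Conditions: i-Bu2AlH (1.05 equiv), CH2Cl2, −78 °C; Rochelle salt work-up
Reagents that add atoms: none
Why: At low temperature the aluminium hemiacetal persists and collapses to the aldehyde only on work-up (partial reduction of an ester), and the α-stereocentre should survive these non-basic conditions if the aldehyde is used at once.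

Step 10
Reactants: 11 (2S,3S)-3-[(tert-butyldimethylsilyl)oxy]-2-methylbutanal; 12 2-(triphenyl-λ5-phosphanylidene)propanal
Product: 13 (2E,4R,5S)-5-[(tert-butyldimethylsilyl)oxy]-2,4-dimethylhex-2-enal
Conditions: PhMe, 90 °C
Reagents that add atoms: none
Why: Wittig olefination with the stabilised α-methyl ylide should give the trisubstituted enal with E geometry and without epimerising the adjacent stereocentre.

Step 11
Reactants: 13 (2E,4R,5S)-5-[(tert-butyldimethylsilyl)oxy]-2,4-dimethylhex-2-enal; 14 diethyl [3-(trimethylsilyl)prop-2-yn-1-yl]phosphonate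
Product: 15 tert-butyl{[(2S,3R,4E,6E)-3,5-dimethyl-9-(trimethylsilyl)nona-4,6-dien-8-yn-2-yl]oxy}dimethylsilane
Conditions: 14, LiN(SiMe3)2, THF, −78 °C; then 13, −78 → 0 °C
Reagents that add atoms: none
Why: Horner–Wadsworth–Emmons olefination with the lithiated propargylic phosphonate turns the enal into the conjugated dienyne and should favour the E-alkene, as is usual for stabilised phosphonate anions.

Step 12
Reactants: 15 tert-butyl{[(2S,3R,4E,6E)-3,5-dimethyl-9-(trimethylsilyl)nona-4,6-dien-8-yn-2-yl]oxy}dimethylsilane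
Product: 16 (2S,3R,4E,6E)-3,5-dimethylnona-4,6-dien-8-yn-2-ol
Conditions: Bu4NF (2.5 equiv), THF, 0 °C → rt
Reagents that add atoms: none
Why: Fluoride cleaves the alkynyl C–Si and the secondary O–Si bond in one operation (desilylation), freeing the terminal alkyne for metalation and leaving a hydroxyl that passes through the key step as its alkoxide.

Step 13
Reactants: 7 (2S,3aR,4S,7aR)-6-chloro-4-{[(tert-butyldimethylsilyl)oxy]methyl}-7-methoxy-7a-methyl-2-(propan-2-yl)-3a,4-dihydro-1,3-benzodioxol-5(7aH)-one; 16 (2S,3R,4E,6E)-3,5-dimethylnona-4,6-dien-8-yn-2-ol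
Product: 19 7,8-O-[(S)-2-methylpropylidene] acetal of (7R,8R,8aS)-5-chloro-7,8-dihydroxy-3-[(1E,3E,5R,6S)-6-hydroxy-3,5-dimethylhepta-1,3-dien-1-yl]-7-methyl-1,7,8,8a-tetrahydro-6H-isochromen-6-one, via propargylic carbinol 17 (not isolated), via hydroxy ynenone 18 (not isolated)
Conditions: 16 (1.5 equiv), n-BuLi (3.0 equiv), THF, −78 °C; CeCl3; then 7, −78 → −30 °C; then 1 M aq. HCl, THF, 0 °C → rt
Reagents that add atoms: water, O
Why: The cerium acetylide of 16 (low basicity, so that 1,2-addition should outrun deprotonation at C8a) adds to the C4a carbonyl of vinylogous ester 7 to give carbinol 17; aqueous acid then hydrolyses the C6 enol ether and dehydrates, which moves the carbonyl to C6 and leaves the alkyne on C4a (Stork–Danheiser alkynylation–transposition, the closest known reaction type), and the same acid removes the primary silyl ether to give hydroxy ynenone 18. In 18 the C1 hydroxyl sits six atoms from C3, the δ-carbon of the C6(=O)–C5(Cl)=C4a–C4≡C3 acceptor, and should add to it in an acid-promoted oxa-Michael (1,6-) addition, after which tautomerisation gives the O2–C3=C4–C4a=C5–C6=O push–pull dienone as the thermodynamic sink. The pyran ring is thus closed by O2–C3 bond formation in the 6-endo-dig mode, with the carbocycle already in place. No stereocentre is created: C7, C8 and C8a are carried through (C8a is no longer α to a carbonyl once 17 has formed) and the E,E-diene is not touched. The step needs 6-endo over 5-exo closure, which the polarisation of the ynenone (electrophilic C3, further stabilised by the dienyl group) should secure; it also needs attack by the C1 hydroxyl alone, which is secured because O7 and O8 are locked in the acetal and the side-chain hydroxyl is remote.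

Step 14
Reactants: 19 7,8-O-[(S)-2-methylpropylidene] acetal of (7R,8R,8aS)-5-chloro-7,8-dihydroxy-3-[(1E,3E,5R,6S)-6-hydroxy-3,5-dimethylhepta-1,3-dien-1-yl]-7-methyl-1,7,8,8a-tetrahydro-6H-isochromen-6-one
Product: 20 (7R,8R,8aS)-5-chloro-7,8-dihydroxy-3-[(1E,3E,5R,6S)-6-hydroxy-3,5-dimethylhepta-1,3-dien-1-yl]-7-methyl-1,7,8,8a-tetrahydro-6H-isochromen-6-one
Conditions: TFA/H2O/THF, 0 °C → rt
Reagents that add atoms: none
Why: Acid-catalysed acetal hydrolysis releases the cis-7,8-diol without touching a stereocentre, and the O2–C3=C4–C4a=C5–C6=O unit, being a doubly vinylogous ester, should tolerate cold aqueous acid.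

## Compound list

1 | 3-methoxy-4-methylphenol | COc1cc(O)ccc1C | starting material
2 | 2-hydroxy-4-methoxy-5-methylbenzaldehyde | COc1cc(O)c(C=O)cc1C | intermediate
3 | 2-(hydroxymethyl)-5-methoxy-4-methylphenol | COc1cc(O)c(CO)cc1C | intermediate
4 | 2-{[(tert-butyldimethylsilyl)oxy]methyl}-5-methoxy-4-methylphenol | COc1cc(O)c(CO[Si](C)(C)C(C)(C)C)cc1C | intermediate
5 | rac-4-hydroxy-5-methoxy-4-methyl-2-{[(tert-butyldimethylsilyl)oxy]methyl}cyclohexa-2,5-dien-1-one (racemate) | COC1=CC(=O)C(CO[Si](C)(C)C(C)(C)C)=CC1(C)O | intermediate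
6 | (2S,3aR,4S,7aR)-4-{[(tert-butyldimethylsilyl)oxy]methyl}-7-methoxy-7a-methyl-2-(propan-2-yl)-3a,4-dihydro-1,3-benzodioxol-5(7aH)-one | O=C1C=C(OC)[C@]2(C)O[C@@H](C(C)C)O[C@@H]2[C@@H]1CO[Si](C)(C)C(C)(C)C | intermediate
7 | (2S,3aR,4S,7aR)-6-chloro-4-{[(tert-butyldimethylsilyl)oxy]methyl}-7-methoxy-7a-methyl-2-(propan-2-yl)-3a,4-dihydro-1,3-benzodioxol-5(7aH)-one | O=C1C(Cl)=C(OC)[C@]2(C)O[C@@H](C(C)C)O[C@@H]2[C@@H]1CO[Si](C)(C)C(C)(C)C | intermediate
8 | ethyl (3S)-3-hydroxybutanoate | CCOC(=O)C[C@H](C)O | starting material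
9 | ethyl (2S,3S)-3-hydroxy-2-methylbutanoate | CCOC(=O)[C@@H](C)[C@H](C)O | intermediate
10 | ethyl (2S,3S)-3-[(tert-butyldimethylsilyl)oxy]-2-methylbutanoate | CCOC(=O)[C@@H](C)[C@H](C)O[Si](C)(C)C(C)(C)C | intermediate
11 | (2S,3S)-3-[(tert-butyldimethylsilyl)oxy]-2-methylbutanal | O=C[C@@H](C)[C@H](C)O[Si](C)(C)C(C)(C)C | intermediate
12 | 2-(triphenyl-λ5-phosphanylidene)propanal | CC(C=O)=P(c1ccccc1)(c1ccccc1)c1ccccc1 | starting material
13 | (2E,4R,5S)-5-[(tert-butyldimethylsilyl)oxy]-2,4-dimethylhex-2-enal | O=C/C(C)=C/[C@@H](C)[C@H](C)O[Si](C)(C)C(C)(C)C | intermediate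
14 | diethyl [3-(trimethylsilyl)prop-2-yn-1-yl]phosphonate | CCOP(=O)(CC#C[Si](C)(C)C)OCC | starting material
15 | tert-butyl{[(2S,3R,4E,6E)-3,5-dimethyl-9-(trimethylsilyl)nona-4,6-dien-8-yn-2-yl]oxy}dimethylsilane | C[Si](C)(C)C#C/C=C/C(C)=C/[C@@H](C)[C@H](C)O[Si](C)(C)C(C)(C)C | intermediate
16 | (2S,3R,4E,6E)-3,5-dimethylnona-4,6-dien-8-yn-2-ol | C#C/C=C/C(C)=C/[C@@H](C)[C@H](C)O | intermediate
17 | (2S,3aR,4S,7aR)-6-chloro-4-{[(tert-butyldimethylsilyl)oxy]methyl}-5-[(3E,5E,7R,8S)-8-hydroxy-5,7-dimethylnona-3,5-dien-1-yn-1-yl]-7-methoxy-7a-methyl-2-(propan-2-yl)-3a,4,5,7a-tetrahydro-1,3-benzodioxol-5-ol (propargylic carbinol; both C5 epimers) | OC1(C#C/C=C/C(C)=C/[C@@H](C)[C@H](C)O)C(Cl)=C(OC)[C@]2(C)O[C@@H](C(C)C)O[C@@H]2[C@@H]1CO[Si](C)(C)C(C)(C)C | intermediate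
18 | (2S,3aR,4S,7aR)-6-chloro-4-(hydroxymethyl)-5-[(3E,5E,7R,8S)-8-hydroxy-5,7-dimethylnona-3,5-dien-1-yn-1-yl]-7a-methyl-2-(propan-2-yl)-3a,4-dihydro-1,3-benzodioxol-7(7aH)-one (hydroxy ynenone) | O=C1C(Cl)=C(C#C/C=C/C(C)=C/[C@@H](C)[C@H](C)O)[C@@H](CO)[C@H]2O[C@H](C(C)C)O[C@@]12C | intermediate
19 | 7,8-O-[(S)-2-methylpropylidene] acetal of (7R,8R,8aS)-5-chloro-7,8-dihydroxy-3-[(1E,3E,5R,6S)-6-hydroxy-3,5-dimethylhepta-1,3-dien-1-yl]-7-methyl-1,7,8,8a-tetrahydro-6H-isochromen-6-one | CC(/C=C/C1=CC2=C(Cl)C(=O)[C@]3(C)O[C@@H](C(C)C)O[C@@H]3[C@@H]2CO1)=C\[C@@H](C)[C@H](C)O | intermediate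
20 | (7R,8R,8aS)-5-chloro-7,8-dihydroxy-3-[(1E,3E,5R,6S)-6-hydroxy-3,5-dimethylhepta-1,3-dien-1-yl]-7-methyl-1,7,8,8a-tetrahydro-6H-isochromen-6-one | CC(/C=C/C1=CC2=C(Cl)C(=O)[C@](C)(O)[C@H](O)[C@@H]2CO1)=C\[C@@H](C)[C@H](C)O | target

## Step count and risks

Total step count: 14. Longest linear sequence: 8 steps (steps 1–6, 13, 14; the side-chain branch, steps 7–12, 13, 14, is equally long).

Steps most likely to fail:

1. Step 5. What may go wrong: too little discrimination between the two quinol enantiomers, or misdirected attack of the hemiacetal oxygen on the methoxy-bearing carbon with exchange of the methoxy group. Fallback: the configuration of C7 is set one step earlier instead of being sorted here. Starting from 4, an enantioselective hydrative dearomatisation with the chiral aryl iodide (R,R)-2,2'-[(2-iodo-1,3-phenylene)bis(oxy)]bis(N-mesitylpropanamide) as catalyst and mCPBA in aqueous MeCN at low temperature should give (4R)-4-hydroxy-5-methoxy-4-methyl-2-{[(tert-butyldimethylsilyl)oxy]methyl}cyclohexa-2,5-dien-1-one F1. The same acetalisation/oxa-Michael addition with 2-methylpropanal, now under the achiral acid (PhO)2P(O)OH and therefore only diastereoselective, returns to the route at 6, whose enantiopurity can be raised by crystallisation.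

2. Step 13. What may go wrong: enolisation at C8a with β-elimination of the acetal oxygen instead of 1,2-addition, or stalling of the cascade before the ring closes. Fallback: the C4–C4a bond is made by cross-coupling and the ring is closed with gold. From 7, nucleophilic O-demethylation (LiCl, DMF, heat) should give (2S,3aR,4S,7aR)-6-chloro-5-hydroxy-4-{[(tert-butyldimethylsilyl)oxy]methyl}-7a-methyl-2-(propan-2-yl)-3a,4-dihydro-1,3-benzodioxol-7(7aH)-one F2, the enol form of the 2-chloro-1,3-dione. O-Triflation (Tf2O, 2,6-lutidine, CH2Cl2, −78 °C) at the less hindered oxygen, the one on C4a rather than the one on C6 next to quaternary C7, gives (2S,3aR,4S,7aR)-6-chloro-4-{[(tert-butyldimethylsilyl)oxy]methyl}-7a-methyl-7-oxo-2-(propan-2-yl)-3a,4,7,7a-tetrahydro-1,3-benzodioxol-5-yl trifluoromethanesulfonate F3. Sonogashira coupling of this triflate with 16 (Pd(PPh3)2Cl2, CuI, Et3N, THF) gives (2S,3aR,4S,7aR)-6-chloro-4-{[(tert-butyldimethylsilyl)oxy]methyl}-5-[(3E,5E,7R,8S)-8-hydroxy-5,7-dimethylnona-3,5-dien-1-yn-1-yl]-7a-methyl-2-(propan-2-yl)-3a,4-dihydro-1,3-benzodioxol-7(7aH)-one F4. HF·pyridine then frees the C1 hydroxyl to give 18, and Ph3PAuNTf2 (cat.) in CH2Cl2 effects the 6-endo-dig hydroalkoxylation, so that the route is rejoined at 19.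

3. Step 4. What may go wrong: capture of water at an ortho carbon or over-oxidation of the electron-rich ring, which lowers the share of para-quinol. Fallback: the ring is dearomatised with singlet oxygen instead of trivalent iodine. From 4, KHSO5 (Oxone) and NaHCO3 in aqueous MeCN (singlet oxygen formed in situ) should add at the para carbon to give rac-4-hydroperoxy-5-methoxy-4-methyl-2-{[(tert-butyldimethylsilyl)oxy]methyl}cyclohexa-2,5-dien-1-one F5, which dimethyl sulfide reduces to return to the route at 5.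

Further compounds
F1 | step 5 | (4R)-4-hydroxy-5-methoxy-4-methyl-2-{[(tert-butyldimethylsilyl)oxy]methyl}cyclohexa-2,5-dien-1-one | COC1=CC(=O)C(CO[Si](C)(C)C(C)(C)C)=C[C@@]1(C)O
F2 | step 13 | (2S,3aR,4S,7aR)-6-chloro-5-hydroxy-4-{[(tert-butyldimethylsilyl)oxy]methyl}-7a-methyl-2-(propan-2-yl)-3a,4-dihydro-1,3-benzodioxol-7(7aH)-one | O=C1C(Cl)=C(O)[C@@H](CO[Si](C)(C)C(C)(C)C)[C@H]2O[C@H](C(C)C)O[C@@]12C
F3 | step 13 | (2S,3aR,4S,7aR)-6-chloro-4-{[(tert-butyldimethylsilyl)oxy]methyl}-7a-methyl-7-oxo-2-(propan-2-yl)-3a,4,7,7a-tetrahydro-1,3-benzodioxol-5-yl trifluoromethanesulfonate | O=C1C(Cl)=C(OS(=O)(=O)C(F)(F)F)[C@@H](CO[Si](C)(C)C(C)(C)C)[C@H]2O[C@H](C(C)C)O[C@@]12C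
F4 | step 13 | (2S,3aR,4S,7aR)-6-chloro-4-{[(tert-butyldimethylsilyl)oxy]methyl}-5-[(3E,5E,7R,8S)-8-hydroxy-5,7-dimethylnona-3,5-dien-1-yn-1-yl]-7a-methyl-2-(propan-2-yl)-3a,4-dihydro-1,3-benzodioxol-7(7aH)-one | O=C1C(Cl)=C(C#C/C=C/C(C)=C/[C@@H](C)[C@H](C)O)[C@@H](CO[Si](C)(C)C(C)(C)C)[C@H]2O[C@H](C(C)C)O[C@@]12C
F5 | step 4 | rac-4-hydroperoxy-5-methoxy-4-methyl-2-{[(tert-butyldimethylsilyl)oxy]methyl}cyclohexa-2,5-dien-1-one | COC1=CC(=O)C(CO[Si](C)(C)C(C)(C)C)=CC1(C)OO
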